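Watch the early minutes of the flask, where L, G and Z compete for J while J also decays to D.

    L + J → L.J (k1 = 3.26 L mol⁻¹ min⁻¹)
    G + J → G.J (k2 = 1.85 L mol⁻¹ min⁻¹)
    Z + J → Z.J (k3 = 5.43 L mol⁻¹ min⁻¹)
    J → D (k4 = 0.0711 min⁻¹)

L 0.42 M; J 1.50 equiv; G 5.00 equiv; Z 0.200 equiv; time 3.0 h

- why nothing more happens at 3.0 h, or that something still does (all of L has reacted / it is still moving / J has run out first / forward and back rates have come level)
- share of the L used up at 3.0 h
- L.J at 3.0 h, in percent of the L charged

- the reaction counts as stopped when no species that holds the L changes by six tenths of a point or more over the second half of the time
- run time (flask): 3.0 h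

First ask which given numbers must be known well, and reckon them by hand at the charged concentrations. Each partner removes J at its own rate: G at 3.89 min⁻¹, L at 1.37 min⁻¹, Z at 0.456 min⁻¹, and the decay at 0.0711 min⁻¹, together 5.78 min⁻¹. An error in the charge of J passes straight into the outcome. An error in the charge of G or in its constant counts with its share of J's loss, 67.3%. Z counts with 7.89% and the decay with 1.23%, so know G well and spare the effort on the decay.

Now take the numbers themselves. J's lifetime at the charge is 0.173 min, so the run time of 3.0 h spans 1040 of them and need not be known well. L's lifetime under the charged J is 0.487 min. Their ratio, 0.355, is the lifetime count: how many lifetimes of L the J lasts. The share of L used up is one minus the exponential of minus this count, which gives my reckoning of 29.9%. It holds G, L and Z at their charge while they fall as they react, which makes it lean low.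

The forecast stands above my reckoning: J has run out first, with 33.8% of L used up and 33.8% as L.J, on the grounds that “J runs out within minutes, so L stops well short of complete conversion”.

The simulated flask ends with this verdict: J has run out first, with 33.8% of L used up and 33.8% as L.J. Step 1 had half of its turnover behind it at 0.124 min, and at 0.300 h J, the limiting reagent, stood at 0% of its charge, with L at 66.2%. From then until 3.00 h L stayed at 66.2% and L.J at 33.8%. The neighbour flask charged with 0.380 equiv of J has a lifetime count of 0.0900, which gives 8.61%, and that flask reached 8.90%.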